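The target is a cyclohexa-1,3-diene (ring atoms C1–C6; C7 is the CH2OBz carbon on C1) whose inner diene carbons C2 and C3 carry only hydrogen. That CH=CH pair is therefore taken from acetylene and inserted between the two alkene termini of an acyclic, enantiopure 1,5-diene that already holds C5–OBz, C6–OSi and C7–OBz. One ruthenium-catalysed tandem cross enyne/ring-closing metathesis makes C3=C4, C1=C2 and the carbocycle, and creates no stereocentre. The precursor is a syn-configured 3,4-dioxygenated hexa-1,5-diene with one vinyl end and one 2-(benzoyloxymethyl)-substituted methylidene end. It comes from an asymmetric (Z)-γ-alkoxyallylboration, and its syn pair becomes the trans-5R,6R pair of the ring.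

Key step: step 7

Remark: the target numbering (ring C1–C6, exocyclic C7) is kept for all open-chain compounds. The target SMILES reads 5R,6R, so O5 and O6 are trans on the ring, which corresponds to a syn (threo) diol in the open chain.

Step 1
Reactants: 1 2-methylidenepropane-1,3-diol; 2 benzoyl chloride
Product: 3 2-(hydroxymethyl)prop-2-en-1-yl benzoate
Conditions: 1 (3 equiv), BzCl (1 equiv), Et3N, CH2Cl2/THF, −10 °C
Reagents that add atoms: benzoyl chloride (2), O=C(Cl)c1ccccc1
Why: Einhorn-type O-acylation of two equivalent hydroxyls, in which the excess of the water-soluble diol keeps double benzoylation low and the surplus is washed out.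

Step 2
Reactants: 3 2-(hydroxymethyl)prop-2-en-1-yl benzoate
Product: 4 2-formylprop-2-en-1-yl benzoate
Conditions: activated MnO2 (excess), CH2Cl2, rt; filtration, used at once
Reagents that add atoms: none
Why: MnO2 oxidation of a primary allylic alcohol stops at the enal under neutral heterogeneous conditions that spare the allylic benzoate, and filtration is the only work-up the sensitive enal has to bear.

Step 3
Reactants: 4 2-formylprop-2-en-1-yl benzoate; 5 allyl 4-methoxybenzyl ether; 6 (−)-B-methoxydiisopinocampheylborane (from (+)-α-pinene)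
Product: 11 (3R,4R)-3-hydroxy-4-[(4-methoxybenzyl)oxy]-2-methylidenehex-5-en-1-yl benzoate, via allyllithium 7 (not isolated), via borate complex 8 (not isolated), via allylborane 9 (not isolated), via borinate 10 (not isolated)
Conditions: 5, s-BuLi, THF, −78 °C; 6, −78 °C; BF3·OEt2, −78 °C; 4, −78 °C; then NaBO3·4H2O, THF/H2O, 0 °C to rt
Reagents that add atoms: allyl 4-methoxybenzyl ether (5), C=CCOCc1ccc(OC)cc1
Why: Brown asymmetric γ-alkoxyallylboration, in which chelation-controlled metalation fixes the Z allyl geometry, the closed Zimmerman–Traxler chair turns it into the syn C5/C6 relationship, the isopinocampheyl groups derived from (+)-α-pinene direct attack to the Si face of the formyl group (5R and 6R), and perborate replaces alkaline peroxide in the work-up to spare the benzoate.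

Step 4
Reactants: 11 (3R,4R)-3-hydroxy-4-[(4-methoxybenzyl)oxy]-2-methylidenehex-5-en-1-yl benzoate
Product: 12 (3R,4R)-3-[(tert-butyldimethylsilyl)oxy]-4-[(4-methoxybenzyl)oxy]-2-methylidenehex-5-en-1-yl benzoate
Conditions: TBSOTf, 2,6-lutidine, CH2Cl2, −78 to 0 °C
Reagents that add atoms: tert-butyldimethylsilyl trifluoromethanesulfonate, CC(C)(C)[Si](C)(C)OS(=O)(=O)C(F)(F)F
Why: Silylation of the hindered O6 hydroxyl with a silyl triflate and a non-nucleophilic base is a standard protection that touches no stereocentre, reserves O6 for the final free hydroxyl and adds the bulk that later biases the C5–C6 rotamer.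

Step 5
Reactants: 12 (3R,4R)-3-[(tert-butyldimethylsilyl)oxy]-4-[(4-methoxybenzyl)oxy]-2-methylidenehex-5-en-1-yl benzoate
Product: 13 (3R,4R)-3-[(tert-butyldimethylsilyl)oxy]-4-hydroxy-2-methylidenehex-5-en-1-yl benzoate
Conditions: DDQ, CH2Cl2/pH 7 buffer (10:1), 0 °C
Reagents that add atoms: none
Why: Oxidative PMB cleavage (hydride abstraction by DDQ, then hydrolysis of the oxocarbenium ion) leaves the silyl ether, the benzoate and both unconjugated alkenes intact, and it is placed before ring closure because DDQ would dehydrogenate the cyclohexadiene.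

Step 6
Reactants: 13 (3R,4R)-3-[(tert-butyldimethylsilyl)oxy]-4-hydroxy-2-methylidenehex-5-en-1-yl benzoate; 2 benzoyl chloride
Product: 14 (3R,4R)-5-[(benzoyloxy)methyl]-4-[(tert-butyldimethylsilyl)oxy]hexa-1,5-dien-3-yl benzoate
Conditions: BzCl, pyridine, DMAP (cat.), CH2Cl2, 0 °C to rt
Reagents that add atoms: benzoyl chloride (2), O=C(Cl)c1ccccc1
Why: DMAP-catalysed O-acylation takes place at oxygen with retention at C5, and the weakly basic medium forms no alkoxide that could start an O6 to O5 silyl shift.

Step 7
Reactants: 14 (3R,4R)-5-[(benzoyloxy)methyl]-4-[(tert-butyldimethylsilyl)oxy]hexa-1,5-dien-3-yl benzoate; 15 acetylene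
Product: 16 [(5R,6R)-5-(benzoyloxy)-6-[(tert-butyldimethylsilyl)oxy]cyclohexa-1,3-dien-1-yl]methyl benzoate
Conditions: (H2IMes)Cl2Ru(=CH-2-iPrOC6H4) (second-generation Hoveyda–Grubbs catalyst, H2IMes = 1,3-dimesitylimidazolidin-2-ylidene, 10 mol % in two portions), acetone-free C2H2 (about 5 vol % in Ar, slow stream), 1,4-benzoquinone (10 mol %), toluene (0.005 M), 45 °C
Reagents that add atoms: acetylene (15), C#C
Why: Proposed new method: the ruthenium carbene first exchanges onto the monosubstituted C4 vinyl group of 14, [2+2] addition of acetylene and opening of the ruthenacyclobutene then make C3=C4 and move the carbene to C2, and this vinylcarbene closes onto the C1 methylidene to make C1=C2 and release Ru=CH2, which reloads on the next molecule of 14 with loss of ethylene. The closest known reaction type is the ruthenium-catalysed tandem cross enyne metathesis/ring-closing metathesis of 1,5-hexadienes with terminal alkynes to 1,3-cyclohexadienes; acetylene as the alkyne, the diene as limiting partner and closure of a vinylcarbene onto this 1,1-disubstituted alkene are untested, although ring-closing metathesis onto CH2=C(CH2OR)CH(OR') units is routine for ordinary dienes. The single ring (C1–C6, six-membered) closes in the ring-closing metathesis mode of a dienyl carbene, and both new double bonds end up endocyclic. No stereocentre is formed, and C5 and C6 are spectators whose C–O and C–H bonds are not touched. Three selectivities are needed: loading at C4 and not at C1 (the methylidene is shielded by CH2OBz and CH(OTBS)), six-ring closure and not direct diene closure (a cyclobutene is excluded by strain), and a cis C3=C4 vinylcarbene, since only that isomer reaches C1 while the trans isomer is lost to an open triene; the anti arrangement preferred by the bulky OBz and OTBS groups of the syn diol holds C4 and C1 gauche and should make closure faster than bimolecular escape. A low stationary acetylene concentration, argon sparging of ethylene and a phosphine-free catalyst are chosen to hold back acetylene oligomerisation, butadiene formation and methylidene decay.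

Step 8
Reactants: 16 [(5R,6R)-5-(benzoyloxy)-6-[(tert-butyldimethylsilyl)oxy]cyclohexa-1,3-dien-1-yl]methyl benzoate
Product: 17 [(5R,6R)-5-(benzoyloxy)-6-hydroxycyclohexa-1,3-dien-1-yl]methyl benzoate (target)
Conditions: HF·pyridine, pyridine, THF, 0 °C to rt; poured into cold pH 7 buffer
Reagents that add atoms: none
Why: Fluoride-driven Si–O cleavage in a pyridine-buffered, weakly acidic medium forms no alkoxide, so neither an O5 to O6 benzoyl shift nor base-induced elimination to the arene should compete, and acylated trans-dihydrodiols ionise only slowly in acid.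

Compound list
1 | 2-methylidenepropane-1,3-diol | C=C(CO)CO | starting material
2 | benzoyl chloride | O=C(Cl)c1ccccc1 | starting material
3 | 2-(hydroxymethyl)prop-2-en-1-yl benzoate | C=C(CO)COC(=O)c1ccccc1 | intermediate
4 | 2-formylprop-2-en-1-yl benzoate | C=C(C=O)COC(=O)c1ccccc1 | intermediate
5 | allyl 4-methoxybenzyl ether | C=CCOCc1ccc(OC)cc1 | starting material
6 | (−)-B-methoxydiisopinocampheylborane | COB([C@@H]1C[C@@H]2C[C@H]([C@H]1C)C2(C)C)[C@@H]1C[C@@H]2C[C@H]([C@H]1C)C2(C)C | starting material
7 | (Z)-3-[(4-methoxybenzyl)oxy]prop-2-en-1-yllithium | [Li]C/C=C\OCc1ccc(OC)cc1 | intermediate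
8 | lithium diisopinocampheyl(methoxy)[(Z)-3-{(4-methoxybenzyl)oxy}allyl]borate | [Li+].CO[B-](C/C=C\OCc1ccc(OC)cc1)([C@@H]1C[C@@H]2C[C@H]([C@H]1C)C2(C)C)[C@@H]1C[C@@H]2C[C@H]([C@H]1C)C2(C)C | intermediate
9 | diisopinocampheyl[(Z)-3-{(4-methoxybenzyl)oxy}allyl]borane | B(C/C=C\OCc1ccc(OC)cc1)([C@@H]1C[C@@H]2C[C@H]([C@H]1C)C2(C)C)[C@@H]1C[C@@H]2C[C@H]([C@H]1C)C2(C)C | intermediate
10 | O6-diisopinocampheylborinate of 11 | C=C[C@@H](OCc1ccc(OC)cc1)[C@H](OB([C@@H]1C[C@@H]2C[C@H]([C@H]1C)C2(C)C)[C@@H]1C[C@@H]2C[C@H]([C@H]1C)C2(C)C)C(=C)COC(=O)c1ccccc1 | intermediate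
11 | (3R,4R)-3-hydroxy-4-[(4-methoxybenzyl)oxy]-2-methylidenehex-5-en-1-yl benzoate | C=C[C@@H](OCc1ccc(OC)cc1)[C@H](O)C(=C)COC(=O)c1ccccc1 | intermediate
12 | (3R,4R)-3-[(tert-butyldimethylsilyl)oxy]-4-[(4-methoxybenzyl)oxy]-2-methylidenehex-5-en-1-yl benzoate | C=C[C@@H](OCc1ccc(OC)cc1)[C@H](O[Si](C)(C)C(C)(C)C)C(=C)COC(=O)c1ccccc1 | intermediate
13 | (3R,4R)-3-[(tert-butyldimethylsilyl)oxy]-4-hydroxy-2-methylidenehex-5-en-1-yl benzoate | C=C[C@@H](O)[C@H](O[Si](C)(C)C(C)(C)C)C(=C)COC(=O)c1ccccc1 | intermediate
14 | (3R,4R)-5-[(benzoyloxy)methyl]-4-[(tert-butyldimethylsilyl)oxy]hexa-1,5-dien-3-yl benzoate | C=C[C@@H](OC(=O)c1ccccc1)[C@H](O[Si](C)(C)C(C)(C)C)C(=C)COC(=O)c1ccccc1 | intermediate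
15 | acetylene | C#C | starting material
16 | [(5R,6R)-5-(benzoyloxy)-6-[(tert-butyldimethylsilyl)oxy]cyclohexa-1,3-dien-1-yl]methyl benzoate | O=C(OCC1=CC=C[C@@H](OC(=O)c2ccccc2)[C@@H]1O[Si](C)(C)C(C)(C)C)c1ccccc1 | intermediate
17 | [(5R,6R)-5-(benzoyloxy)-6-hydroxycyclohexa-1,3-dien-1-yl]methyl benzoate | O=C(OCC1=CC=C[C@@H](OC(=O)c2ccccc2)[C@@H]1O)c1ccccc1 | target

Total step count: 8. Longest linear sequence: 8 steps (1 to 17).

Steps most likely to fail

Step 7. Several processes may defeat it:
- the catalyst may be used up by acetylene oligomerisation;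
- the vinylcarbene may form with trans C3=C4 geometry and drain into open-chain material;
- closure onto the hindered methylidene may be too slow;
- benzoic acid may be lost with aromatisation.

A silylated alkyne is no remedy. The usual regiochemistry would place silicon on C2 and demand a tetrasubstituted C1=C2 bond.

The fallback uses known chemistry, sets out from 11 and returns at 16. It fixes the cis geometry in a temporary ring and adds the two carbons one at a time.
- Silylation of 11 with chloro(dimethyl)vinylsilane and Et3N gives the dimethyl(vinyl)silyl ether F1.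
- Silicon-tethered ring-closing metathesis with Mo(=N-2,6-iPr2C6H3)(=CHCMe2Ph)[OCMe(CF3)2]2 in benzene loads at the C4 vinyl group and gives the six-membered cyclic siloxane F2, in which C3=C4 is necessarily cis.
- Hiyama–Denmark coupling with iodoethene (Pd(dba)2, TBAF, THF, rt) replaces silicon by vinyl with retention and gives the (Z)-dienol F3.
- The operations of steps 4 to 6 (TBSOTf; DDQ; BzCl) then lead through the silyl ether F4 and the C5 alcohol F5 to the (Z)-triene dibenzoate F6.
- An ordinary diene–ene ring-closing metathesis of F6 with (H2IMes)(PCy3)Cl2Ru=CHPh (second-generation Grubbs catalyst, CH2Cl2, 40 °C) closes C1=C2 to give 16.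

Step 3. Facial control by the isopinocampheyl groups may be incomplete on the small, electron-poor 2-substituted enal. Material may also be lost through conjugate attack on the enal or ester cleavage during boron removal.

Step 8. Cleavage of the hindered silyl ether may be slow. Prolonged exposure to acid may then bring ionisation at the allylic C–O bonds with aromatisation, or a benzoyl shift between O5 and O6.

The fallback sets out from 14 and returns at 17 by reversing the order of events.
- The silyl ether is removed from open-chain 14 with HF·pyridine, where no arene can form, to give the hydroxy diene F7.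
- F7 is then taken through the conditions of step 7, so that ring closure under neutral conditions is the last operation. A free allylic hydroxyl next to the methylidene is tolerated by ruthenium carbenes and tends to speed up metathesis at the adjacent alkene.

Further compounds
F1 | step 7 | (3R,4R)-3-{[dimethyl(vinyl)silyl]oxy}-4-[(4-methoxybenzyl)oxy]-2-methylidenehex-5-en-1-yl benzoate | C=C[C@@H](OCc1ccc(OC)cc1)[C@H](O[Si](C)(C)C=C)C(=C)COC(=O)c1ccccc1
F2 | step 7 | 2-{(5R,6R)-5-[(4-methoxybenzyl)oxy]-2,2-dimethyl-5,6-dihydro-2H-1,2-oxasilin-6-yl}prop-2-en-1-yl benzoate | C[Si]1(C)C=C[C@@H](OCc2ccc(OC)cc2)[C@H](O1)C(=C)COC(=O)c1ccccc1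
F3 | step 7 | (3R,4R,5Z)-3-hydroxy-4-[(4-methoxybenzyl)oxy]-2-methylideneocta-5,7-dien-1-yl benzoate | C=C/C=C\[C@@H](OCc1ccc(OC)cc1)[C@H](O)C(=C)COC(=O)c1ccccc1
F4 | step 7 | (3R,4R,5Z)-3-[(tert-butyldimethylsilyl)oxy]-4-[(4-methoxybenzyl)oxy]-2-methylideneocta-5,7-dien-1-yl benzoate | C=C/C=C\[C@@H](OCc1ccc(OC)cc1)[C@H](O[Si](C)(C)C(C)(C)C)C(=C)COC(=O)c1ccccc1
F5 | step 7 | (3R,4R,5Z)-3-[(tert-butyldimethylsilyl)oxy]-4-hydroxy-2-methylideneocta-5,7-dien-1-yl benzoate | C=C/C=C\[C@@H](O)[C@H](O[Si](C)(C)C(C)(C)C)C(=C)COC(=O)c1ccccc1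
F6 | step 7 | (3R,4R,5Z)-4-(benzoyloxy)-3-[(tert-butyldimethylsilyl)oxy]-2-methylideneocta-5,7-dien-1-yl benzoate | C=C/C=C\[C@@H](OC(=O)c1ccccc1)[C@H](O[Si](C)(C)C(C)(C)C)C(=C)COC(=O)c1ccccc1
F7 | step 8 | (3R,4R)-5-[(benzoyloxy)methyl]-4-hydroxyhexa-1,5-dien-3-yl benzoate | C=C[C@@H](OC(=O)c1ccccc1)[C@H](O)C(=C)COC(=O)c1ccccc1
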